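**Retrosynthetic overview**
1. The 4'-OH is released last from a benzyl ether; flavone 17 already holds every other atom of the target.
2. The strategy rests on the C4 carbonyl of the 4-pyranone (ring C), which sits between C3 and C4a of the fully substituted ring A. C4 is removed as carbon monoxide, C2–C3 (with ring B) as aryl alkyne 13, and O1/C8a/C4a as o-iodophenol 8, whose only ring carbon without oxygen is the future C4a.
3. Iodophenol 8 comes from 2,3,4-trimethoxybenzaldehyde by exchange of CHO for OH, O-methylation, directed metalation/borylation/oxidation and iodination of the one remaining CH.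
4. Alkyne 13 comes from syringaldehyde by O-benzylation and one-carbon homologation of the aldehyde.
5. Ring order: rings A and B are bought as benzenes; ring C is the only ring built, closed in the step that joins the two halves.

Key step: step 8

Remark on the chemistry: enaminone 16 is drawn as the E isomer; its alkene geometry has no bearing on the ring closure, since either isomer can cyclise.

**Step 1**
Reactants: 1 2,3,4-trimethoxybenzaldehyde
Product: 2 2,3,4-trimethoxyphenyl formate
Conditions: mCPBA (1.3 equiv), CH2Cl2, 0 °C to rt; NaHCO3 wash, crude product carried on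
Reagents that add atoms: meta-chloroperoxybenzoic acid (mCPBA), O=C(OO)c1cccc(Cl)c1
Why: Baeyer–Villiger oxidation, in which the electron-rich trimethoxyphenyl group of the Criegee adduct migrates in preference to hydride, so the aryl formate should form rather than the benzoic acid.

**Step 2**
Reactants: 2 2,3,4-trimethoxyphenyl formate
Product: 3 2,3,4-trimethoxyphenol
Conditions: K2CO3 (0.2 equiv), MeOH, rt, under N2; dilute HCl work-up
Reagents that add atoms: none
Why: Base-catalysed methanolysis (transesterification) of the labile aryl formate, which should release the phenol and methyl formate while the methyl ethers stay untouched.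

**Step 3**
Reactants: 3 2,3,4-trimethoxyphenol
Product: 4 1,2,3,4-tetramethoxybenzene
Conditions: MeI (1.5 equiv), K2CO3 (2 equiv), DMF, rt
Reagents that add atoms: iodomethane, CI
Why: Williamson ether synthesis, SN2 attack of the phenoxide on iodomethane, with no competing nucleophile in the molecule.

**Step 4**
Reactants: 4 1,2,3,4-tetramethoxybenzene
Product: 7 2,3,4,5-tetramethoxyphenol, via aryllithium 5 (not isolated), via dimethyl arylboronate 6 (not isolated)
Conditions: n-BuLi (1.2 equiv), TMEDA (1.2 equiv), THF, 0 °C to rt; B(OMe)3 (2 equiv), −78 °C to rt; AcOH, 30% aq. H2O2, 0 °C to rt; Na2S2O3 quench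
Reagents that add atoms: hydrogen peroxide, OO (the new phenol oxygen); n-butyllithium, [Li]CCCC, and trimethyl borate, COB(OC)OC, leave atoms only in intermediates 5 and 6
Why: Methoxy-directed ortho-metalation at either of the two symmetry-equivalent ring CH positions, borate trapping and boronate oxidation (aryl shift from boron to oxygen) should place the hydroxyl on the carbon that carried lithium.

**Step 5**
Reactants: 7 2,3,4,5-tetramethoxyphenol
Product: 8 2-iodo-3,4,5,6-tetramethoxyphenol
Conditions: N-iodosuccinimide (1.05 equiv), CH2Cl2, −20 to 0 °C, dark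
Reagents that add atoms: N-iodosuccinimide, O=C1CCC(=O)N1I
Why: Electrophilic aromatic iodination at the single remaining ring CH, which is ortho to the free hydroxyl, so only one regioisomer is possible; low temperature and one equivalent of reagent should limit oxidation of the ring.

**Step 6**
Reactants: 9 syringaldehyde (4-hydroxy-3,5-dimethoxybenzaldehyde); 10 benzyl bromide
Product: 11 4-benzyloxy-3,5-dimethoxybenzaldehyde
Conditions: K2CO3 (2 equiv), DMF, 60 °C
Reagents that add atoms: benzyl bromide (10), BrCc1ccccc1
Why: Williamson etherification; warm K2CO3/DMF should overcome the two flanking methoxy groups, and the non-enolisable aldehyde is inert to these conditions.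

**Step 7**
Reactants: 11 4-benzyloxy-3,5-dimethoxybenzaldehyde; 12 dimethyl (1-diazo-2-oxopropyl)phosphonate (Ohira–Bestmann reagent)
Product: 13 4-benzyloxy-3,5-dimethoxyphenylacetylene (2-benzyloxy-5-ethynyl-1,3-dimethoxybenzene)
Conditions: 12 (1.3 equiv), K2CO3 (2 equiv), MeOH/THF, 0 °C to rt
Reagents that add atoms: dimethyl (1-diazo-2-oxopropyl)phosphonate (12), COP(=O)(OC)C(=[N+]=[N-])C(C)=O (its diazo carbon becomes the terminal alkyne carbon)
Why: Ohira–Bestmann variant of the Seyferth–Gilbert homologation: methanolysis of the acetyl group frees the diazomethylphosphonate anion, which olefinates the aldehyde; loss of N2 and a 1,2-hydrogen shift in the alkylidene carbene should give the terminal alkyne under base mild enough for the benzyl ether.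

**Step 8**
Reactants: 8 2-iodo-3,4,5,6-tetramethoxyphenol; 13 4-benzyloxy-3,5-dimethoxyphenylacetylene (1.5 equiv); 14 carbon monoxide
Product: 17 4'-benzyloxy-3',5,5',6,7,8-hexamethoxyflavone, via o-hydroxyaryl ynone 15 (not isolated), via enaminone 16 (not isolated)
Conditions: PdCl2(dppf) (5 mol %; dppf = 1,1'-bis(diphenylphosphino)ferrocene), CO (15 bar), Et2NH (solvent), 100 °C, autoclave
Reagents that add atoms: carbon monoxide (14), [C-]#[O+] (becomes C4 and its oxygen); diethylamine, CCNCC, leaves atoms only in intermediate 16
Why: The divalent palladium precatalyst is reduced in the flask to zerovalent palladium, which inserts into the C–I bond of 8; migratory insertion of CO gives an aroyl–palladium species that is alkynylated by amine-deprotonated 13 and reductively eliminates ynone 15, forming the C4a–C4 and C4–C3 bonds. Diethylamine then adds to the ynone to give enaminone 16, and the ortho phenol oxygen attacks the amine-bearing carbon and expels diethylamine, forming O1–C2 and closing ring C by a 6-endo addition–elimination (formally 6-endo-dig with respect to 15). The closest known reaction type is the palladium-catalysed carbonylative annulation of o-iodophenols with terminal arylacetylenes in a secondary amine to give flavones, applied here to an iodophenol substituted on both sides of the C–I bond. No stereocentre is formed, and the C2–C3 double bond is fixed inside the pyranone. Two selectivities are needed: CO insertion before alkynylation (otherwise direct coupling and 5-endo closure to a 2-arylbenzofuran), which the CO overpressure, the absence of copper and the fast aryl migration of the electron-rich aryl–palladium should secure, and 6-endo rather than 5-exo closure (aurone), which the passage through the enaminone should secure because its beta carbon is the only electrophilic site. Compound 8 has one C–I bond, one free OH and no other open ring position, so no regiochemical alternative exists, and all other oxygens are capped as methyl or benzyl ethers.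

**Step 9**
Reactants: 17 4'-benzyloxy-3',5,5',6,7,8-hexamethoxyflavone
Product: 18 4'-hydroxy-3',5,5',6,7,8-hexamethoxyflavone
Conditions: H2 (1 atm), 10% Pd/C, EtOAc/MeOH, rt; stopped after uptake of one equivalent of H2
Reagents that add atoms: none
Why: Catalytic hydrogenolysis of the benzylic C–O bond; the C2–C3 bond belongs to the aromatic 4-pyranone (a vinylogous ester) and should be reduced much more slowly, and aryl methyl ethers are inert.

**Compound list**
1 | 2,3,4-trimethoxybenzaldehyde | COc1ccc(C=O)c(OC)c1OC | starting material
2 | 2,3,4-trimethoxyphenyl formate | COc1ccc(OC=O)c(OC)c1OC | intermediate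
3 | 2,3,4-trimethoxyphenol | COc1ccc(O)c(OC)c1OC | intermediate
4 | 1,2,3,4-tetramethoxybenzene | COc1ccc(OC)c(OC)c1OC | intermediate
5 | (2,3,4,5-tetramethoxyphenyl)lithium | [Li]c1cc(OC)c(OC)c(OC)c1OC | intermediate (not isolated)
6 | dimethyl (2,3,4,5-tetramethoxyphenyl)boronate | COB(OC)c1cc(OC)c(OC)c(OC)c1OC | intermediate (not isolated)
7 | 2,3,4,5-tetramethoxyphenol | COc1cc(O)c(OC)c(OC)c1OC | intermediate
8 | 2-iodo-3,4,5,6-tetramethoxyphenol | COc1c(O)c(I)c(OC)c(OC)c1OC | intermediate
9 | syringaldehyde (4-hydroxy-3,5-dimethoxybenzaldehyde) | COc1cc(C=O)cc(OC)c1O | starting material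
10 | benzyl bromide | BrCc1ccccc1 | starting material
11 | 4-benzyloxy-3,5-dimethoxybenzaldehyde | COc1cc(C=O)cc(OC)c1OCc1ccccc1 | intermediate
12 | dimethyl (1-diazo-2-oxopropyl)phosphonate (Ohira–Bestmann reagent) | COP(=O)(OC)C(=[N+]=[N-])C(C)=O | starting material
13 | 4-benzyloxy-3,5-dimethoxyphenylacetylene | C#Cc1cc(OC)c(OCc2ccccc2)c(OC)c1 | intermediate
14 | carbon monoxide | [C-]#[O+] | starting material
15 | 3-(4-benzyloxy-3,5-dimethoxyphenyl)-1-(2-hydroxy-3,4,5,6-tetramethoxyphenyl)prop-2-yn-1-one | COc1cc(C#CC(=O)c2c(O)c(OC)c(OC)c(OC)c2OC)cc(OC)c1OCc1ccccc1 | intermediate (not isolated)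
16 | (E)-3-(4-benzyloxy-3,5-dimethoxyphenyl)-3-(diethylamino)-1-(2-hydroxy-3,4,5,6-tetramethoxyphenyl)prop-2-en-1-one | CCN(CC)/C(=C/C(=O)c1c(O)c(OC)c(OC)c(OC)c1OC)c1cc(OC)c(OCc2ccccc2)c(OC)c1 | intermediate (not isolated)
17 | 4'-benzyloxy-3',5,5',6,7,8-hexamethoxyflavone | COc1cc(-c2cc(=O)c3c(OC)c(OC)c(OC)c(OC)c3o2)cc(OC)c1OCc1ccccc1 | intermediate
18 | 4'-hydroxy-3',5,5',6,7,8-hexamethoxyflavone | COc1cc(-c2cc(=O)c3c(OC)c(OC)c(OC)c(OC)c3o2)cc(OC)c1O | target

**Step count**
Total: 9 steps. Longest linear sequence: 7 steps (steps 1, 2, 3, 4, 5, 8, 9); the alkyne branch (steps 6, 7) joins at step 8.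

**Steps most likely to fail**

1. Step 8. Oxidative addition at the C–I bond flanked by OH and OMe may be slow. The aroyl–palladium may then be captured by diethylamine (aminocarbonylation to a salicylamide), or copper-free direct coupling followed by 5-endo closure may compete with the three-component path. Fallback, setting out from phenol 7 and aldehyde 11 and returning at flavone 17: Friedel–Crafts C-acetylation of 7 at its only free ring position (AcOH, BF3·OEt2, 80 °C) should give 1-(2-hydroxy-3,4,5,6-tetramethoxyphenyl)ethanone F1. Claisen–Schmidt condensation of F1 with 11 (KOH, EtOH, rt) should give (E)-3-(4-benzyloxy-3,5-dimethoxyphenyl)-1-(2-hydroxy-3,4,5,6-tetramethoxyphenyl)prop-2-en-1-one F2. Oxidative cyclisation of this 2'-hydroxychalcone (catalytic I2, DMSO, 120 °C) should give 17, which re-enters the route at step 9.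

2. Step 5. The pentaoxygenated phenol may be oxidised by the iodinating agent (oxidative demethylation to a methoxy-p-benzoquinone) faster than it is iodinated at carbon. Fallback, setting out from 7 and returning at 8: protection of the phenol (MOMCl, i-Pr2NEt, CH2Cl2) should give 1-(methoxymethoxy)-2,3,4,5-tetramethoxybenzene F3. Directed ortho-lithiation at its only ring CH (n-BuLi, THF, 0 °C) and quench with I2 at −78 °C should give 1-iodo-2-(methoxymethoxy)-3,4,5,6-tetramethoxybenzene F4. Acetal cleavage (HCl, MeOH, rt) should release 8 without an electrophilic oxidant ever meeting the free phenol.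

3. Step 4. Metalation may be incomplete, butyllithium may cleave a methyl ether, or the electron-rich phenol may be over-oxidised by peroxide during the boronate oxidation. Fallback, setting out from 4 and returning at 7: Vilsmeier–Haack formylation (POCl3, DMF, 80 °C) at one of the two equivalent CH positions should give 2,3,4,5-tetramethoxybenzaldehyde F5. Baeyer–Villiger oxidation (mCPBA, CH2Cl2) should give 2,3,4,5-tetramethoxyphenyl formate F6, and methanolysis (K2CO3, MeOH) should give 7.

**Further compounds**
F1 | step 8 | 1-(2-hydroxy-3,4,5,6-tetramethoxyphenyl)ethanone | CC(=O)c1c(O)c(OC)c(OC)c(OC)c1OC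
F2 | step 8 | (E)-3-(4-benzyloxy-3,5-dimethoxyphenyl)-1-(2-hydroxy-3,4,5,6-tetramethoxyphenyl)prop-2-en-1-one | COc1cc(/C=C/C(=O)c2c(O)c(OC)c(OC)c(OC)c2OC)cc(OC)c1OCc1ccccc1
F3 | step 5 | 1-(methoxymethoxy)-2,3,4,5-tetramethoxybenzene | COCOc1cc(OC)c(OC)c(OC)c1OC
F4 | step 5 | 1-iodo-2-(methoxymethoxy)-3,4,5,6-tetramethoxybenzene | COCOc1c(I)c(OC)c(OC)c(OC)c1OC
F5 | step 4 | 2,3,4,5-tetramethoxybenzaldehyde | COc1cc(C=O)c(OC)c(OC)c1OC
F6 | step 4 | 2,3,4,5-tetramethoxyphenyl formate | COc1cc(OC=O)c(OC)c(OC)c1OC
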